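## Analysis of the target

Baeomycesic acid (14) is a depside: two pentasubstituted benzene rings joined only by an aryl ester, with no further ring and no chain. Ring A (C1–C6) carries the ester carbonyl on C1, a hydroxyl on C2, a formyl group on C3, a methoxy group on C4, hydrogen on C5 and a methyl group on C6. Ring B (C1'–C6') carries the free carboxylic acid on C1', a hydroxyl on C2', methyl groups on C3' and C6', hydrogen on C5' and the ester oxygen on C4'. There is no stereocentre and the ester axis rotates freely, so the molecule is achiral and nothing has to be related or controlled. The sensitive groups are the depside link (an activated aryl ester of a salicylic acid, cleaved by alkoxides, amines and hot alcohols), the aromatic aldehyde, and the ring B ortho-hydroxy acid, which decarboxylates easily once free. The synthesis is hard for four reasons: the ester carbonyl sits between the C2 hydroxyl and the C6 methyl group, so direct esterification attacks a shielded acyl carbon; three phenolic oxygens must be told apart, since only O4 is methylated; the formyl group must go to C3 only; and the acid must be released last without harm to the ester link or the aldehyde. The strategy rests on the polyketide pattern of ring A: C1 with its carbonyl, oxygen on C2 and C4, and methyl on C6 are the fold of a linear 3,5,7-trioxooctanoyl chain whose carboxyl carbon is the depside carbonyl bound to O4' of ring B. Ring A can therefore be grown on the ring B oxygen from an open chain, so the crowded ester exists before its flanking substituents do.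

## Retrosynthetic reasoning

**14 back to 13.** The last bond cut is the benzyl–oxygen bond of the ring B ester. The free acid decarboxylates readily and would interfere with every base-mediated step, so it stays masked to the end. A benzyl ester comes off by hydrogenolysis under neutral conditions that leave the aryl ester alone. The forward step must cleave this one C–O bond faster than it reduces the C3 formyl group.

**13 back to 11.** The C3–CHO bond is cut next. In 11, C3 of ring A is the only unsubstituted carbon in the molecule that lies ortho to a free phenol: C1 is taken by the ester, and both neighbours of the 2'-OH (C1' and C3') carry carbon. A formylation delivered from a metal phenoxide therefore has one place to go, passing through the hydroxymethyl stage 12. Carrying the one-carbon unit through the ring synthesis would put a substituent on the central carbon of the polyketide chain and burden the key step, so it is added afterwards.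

**11 back to 10.** The O4–CH3 bond is cut. In 10 the ring A 4-OH is the only phenol not held in a hydrogen bond to an ester carbonyl, and being para to that carbonyl it is the most acidic. The 2-OH and 2'-OH are chelated and flanked on both sides. Methylation comes before formylation because a free 4-OH would open C5 as a second ortho position.

**10 back to 3 and 6.** This is the central disconnection. Ring A is opened at the C1–C6 bond (retro-aldol condensation), giving the open-chain aryl 3,5,7-trioxooctanoate 8 by way of carbinol 9. The bond between the depside carbonyl and O4' is then cut, leaving acylketene 7 and the ring B diol 6. The ketene is stored in its masked form, the diketo-dioxinone 3. Cutting here, and not at the ester of a finished ring A acid, means the forward reaction never attacks a carbonyl flanked by two ortho substituents: the C–O bond forms by addition of a phenol to a ketene and the ring closes afterwards. One operation builds the ring, two skeletal bonds and the full oxygen pattern. Ring B needs no phenol protection, because its chelated, hindered 2'-OH is a much poorer nucleophile than the 4'-OH. The forward step must make the chain C2-to-C7 aldol of 8 win over expulsion of the aryloxide from chain C1.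

**3 back to 2 and 1.** The side chain of 3 is cut between its central methylene and the terminal acetyl group, giving keto-dioxinone 2. The same cut on 2 leads to the purchasable dioxinone 1. Each cut corresponds to a Claisen-type acylation of an enolate by an acetyl donor: first the dienolate of 1 at its 6-methyl carbon, then the dianion of 2 at its terminal methyl carbon. Two successive acetylations are preferred to one acylation with a ketal-masked acetoacetyl unit, because no unmasking is then needed on the cyclisation-prone triketide equivalent.

**6 back to 5 and 4.** The benzyl–oxygen bond of 6 is cut to acid 5, and 5 is traced to its methyl ester 4 (atraric acid), which is purchasable with the whole ring B substitution in place. The ester exchange goes through the free acid because a 2,6-disubstituted benzoate does not transesterify at the acyl carbon. The forward steps are an acylium-type ester cleavage and an O-alkylation of the carboxylate.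

## Alternatives that were turned down

**Alternative 1: Danheiser benzannulation.**
- Disconnection: ring A is cut at C2–C3, C4–C5 and C1–C2, into a vinylketene already esterified to O4' and an alkoxyalkyne.
- Forward key step: irradiation of diazo enone A2, benzyl 2-(benzyloxy)-4-{[(2E)-5-diazo-3-methyl-4-oxopent-2-enoyl]oxy}-3,6-dimethylbenzoate, would give the vinylketene by Wolff rearrangement. [2+2] addition of methoxyalkyne A3, tert-butyl[(3-methoxyprop-2-yn-1-yl)oxy]dimethylsilane, then four-electron opening of the cyclobutenone and six-electron closure, would give phenol A1, benzyl 2-(benzyloxy)-4-{[3-(tert-butyldimethylsilyloxymethyl)-2-hydroxy-4-methoxy-6-methylbenzoyl]oxy}-3,6-dimethylbenzoate.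
- For it: all six positions of ring A are fixed by the connectivity of the two partners. The C3 carbon, the 4-OMe and the free 2-OH arrive differentiated, so neither a selective methylation nor a formylation on the finished depside is needed. On this point it is stronger than the chosen route.
- Against it: A2 needs a ring B phenol with the chelated 2'-OH selectively benzylated, a methylbutenedioic half ester on O4', acid activation and diazoketone formation. A2 also joins an aryl ester to an enone, a sensitive Michael acceptor. A3 is a hydrolytically labile ynol ether that must be made. After the annulation, desilylation, oxidation of the benzylic alcohol and a double hydrogenolysis are still required.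
- Comparison: the step count is clearly higher and the route uses diazo chemistry and photolysis. The chosen strategy offers instead two stable building blocks, an unprotected ring B, and a ring closure that follows from a simple O–H addition.

**Alternative 2: Brassard diene Diels–Alder.**
- Disconnection: ring A is cut at C1–C2 and C5–C6, into the triple bond of a ring B ynoate and a four-carbon dioxygenated diene.
- Forward key step: ynoate A5, benzyl 2-(benzyloxy)-4-(but-2-ynoyloxy)-3,6-dimethylbenzoate, would react with Brassard diene A6, [(1,3-dimethoxybuta-1,3-dien-1-yl)oxy]trimethylsilane. The adduct would aromatise by loss of the acetal methoxy group and the silyl group to A4, benzyl 2-(benzyloxy)-4-(2-hydroxy-4-methoxy-6-methylbenzoyloxy)-3,6-dimethylbenzoate.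
- For it: the depside bond is made by acylating O4' with an unhindered alkynoic acid, which avoids the shielded acyl carbon as well as the chosen route does. The diene delivers 2-OH and 4-OMe already differentiated, which saves the methylation step; here it is stronger.
- Against it: an internal ynoate with a β-methyl group is a sluggish dienophile and needs prolonged heating, under which the ketene acetal diene degrades. The activated aryl ester is open to acyl substitution by the nucleophilic diene. The 2'-OH must be masked (a free phenol would protonate the diene), which costs a selective protection sequence. The C3 formylation is still needed afterwards.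
- Comparison: one step is saved after ring formation but more are spent before it, and the ring is built by a demanding bimolecular cycloaddition. In the chosen route the only bimolecular event is the fast capture of a ketene, and the ring then closes intramolecularly.

**Alternative 3: three-component palladium carbonylation.**
- Disconnection: both bonds of the depside carbonyl (C1–carbonyl and carbonyl–O4') are cut, giving a ring A iodide, the carbonyl carbon and phenol 6.
- Forward key step: oxidative addition of palladium to iodide A8, 3-iodo-2,6-dimethoxy-4-methylbenzaldehyde, carbonyl insertion, and capture of the aroyl palladium by the 4'-phenoxide of 6 would give A7, benzyl 4-(3-formyl-2,4-dimethoxy-6-methylbenzoyloxy)-2-hydroxy-3,6-dimethylbenzoate.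
- For it: it is the most convergent plan. Ring A arrives complete with its formyl group, so no C–H functionalisation is done on the base-sensitive depside, and 6 is used unprotected. On convergence and on avoiding the late formylation it is stronger than the chosen route.
- Against it: the iodide is flanked by OMe and CH3, and the nucleophile is a weakly nucleophilic, electron-poor phenoxide, so both insertion and acyl transfer are slow at a crowded centre. More seriously, A7 carries a 2-OMe that must be cleaved selectively. Both methoxy groups are ortho to the formyl group, so a chelation-controlled Lewis acid demethylation has no clean handle, and the same reagents attack the benzyl ester and the depside link.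
- Comparison: the chosen strategy delivers the 2-OH free and chelated from the ring-forming step, and leaves O4 as the one phenol that can be addressed, so no demethylation is needed.

Key step: step 5

Remark: the target has no stereocentre and no hindered axis, so it is achiral and the single-enantiomer requirement is met by the one structure that exists; compounds 1 and 4 are taken as purchasable.

## Route

Step 1
Reactants: 1 2,2,6-trimethyl-4H-1,3-dioxin-4-one
Product: 2 2,2-dimethyl-6-(2-oxopropyl)-4H-1,3-dioxin-4-one
Conditions: 1 (2.0 equiv), LiHMDS (2.0 equiv), THF, −78 °C; AcCl (1.0 equiv), −78 °C; 1 M HCl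
Reagents that add atoms: acetyl chloride, CC(=O)Cl
Why: Vinylogous Claisen-type C-acylation of the lithium dienolate of 1 at the 6-methyl carbon by an acid chloride. Half an equivalent of electrophile is used because a second dienolate deprotonates the more acidic β-keto product, which also shields it from a second acylation; the regenerated 1 is recovered.

Step 2
Reactants: 2 2,2-dimethyl-6-(2-oxopropyl)-4H-1,3-dioxin-4-one
Product: 3 2,2-dimethyl-6-(2,4-dioxopentyl)-4H-1,3-dioxin-4-one
Conditions: LDA (2.2 equiv), THF, −78 °C; MeC(O)N(OMe)Me (1.0 equiv), −78 → −30 °C; aq. NH4Cl
Reagents that add atoms: N-methoxy-N-methylacetamide, CC(=O)N(C)OC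
Why: Claisen-type acylation of the 1,3-dicarbonyl dianion of 2; the second deprotonation occurs at the terminal methyl group and this last-formed, most basic carbanion attacks the Weinreb amide. The chelated tetrahedral adduct survives until the quench, so the acidic product can neither protonate unreacted dianion nor be acylated again.

Step 3
Reactants: 4 atraric acid (methyl 2,4-dihydroxy-3,6-dimethylbenzoate)
Product: 5 2,4-dihydroxy-3,6-dimethylbenzoic acid
Conditions: conc. H2SO4, 0 °C → rt; then ice–water
Reagents that add atoms: water, O
Why: Acid-mediated acyl–oxygen cleavage of a 2,6-disubstituted benzoate through its acylium ion (AAc1 mechanism), which the ortho- and para-hydroxyl groups stabilise; water quenches the ion to the acid. Short, cold contact should hold back decarboxylation and ring sulfonation.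

Step 4
Reactants: 5 2,4-dihydroxy-3,6-dimethylbenzoic acid
Product: 6 benzyl 2,4-dihydroxy-3,6-dimethylbenzoate
Conditions: BnBr (1.05 equiv), KHCO3 (1.2 equiv), DMF, rt
Reagents that add atoms: benzyl bromide, BrCc1ccccc1
Why: Hydrogencarbonate deprotonates only the carboxylic acid, and the carboxylate is benzylated by SN2 displacement while both phenols stay free. The hindered acid is thus esterified at oxygen, away from the shielded acyl carbon.

Step 5
Reactants: 3 2,2-dimethyl-6-(2,4-dioxopentyl)-4H-1,3-dioxin-4-one; 6 benzyl 2,4-dihydroxy-3,6-dimethylbenzoate
Product: 10 benzyl 4-(2,4-dihydroxy-6-methylbenzoyloxy)-2-hydroxy-3,6-dimethylbenzoate, via acylketene 7 (not isolated), via aryl 3,5,7-trioxooctanoate 8 (not isolated), via aldol carbinol 9 (not isolated)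
Conditions: PhMe, 110 °C, 3 (1.0 equiv) added slowly to 6 (1.5 equiv); cool; Et3N–AcOH buffer, THF, rt; then TsOH (cat.), rt
Reagents that add atoms: none
Why: Heating 3 causes a retro-hetero-Diels–Alder loss of acetone to acylketene 7, whose ketene carbon is captured by the free 4'-OH of 6 to give the aryl triketo ester 8; the closest known reaction type is the thermolysis of diketo-dioxinones in the presence of O–H nucleophiles followed by aldol aromatisation to resorcylates. The 2'-OH does not compete because it is held in a hydrogen bond to the benzyl ester carbonyl and is flanked by C1' and the C3' methyl group, whereas O4' is free. Ring A then closes by a 6-(enolendo)-exo-trig aldol addition of the chain C2 enol of 8 to the C7 methyl ketone (carbinol 9), and dehydration followed by enolisation gives the arene with C1 acyl, C2 OH, C4 OH and C6 methyl. The two stereocentres of 9 form without control and are erased on aromatisation, so the step leaves no stereochemical element. The selectivity needed is aldol closure over acyl substitution at chain C1 with loss of the aryloxide, either lactonisation through the C5 enol oxygen to a 2-pyranone or Claisen closure from C6 to an acylphloroglucinol. A weakly acidic amine–acetate buffer keeps the enolate concentration, and with it aryloxide expulsion, low; the terminal methyl ketone is the least hindered and most electrophilic ketone of 8, and aromatisation makes the aldol path irreversible. Slow addition of 3 to an excess of 6 keeps the concentration of 7 low, against its cyclisation onto its own enol oxygen and against dimerisation. The hindered aroyl–oxygen bond is thus made at the ketene stage, before the substituents that shield it exist.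

Step 6
Reactants: 10 benzyl 4-(2,4-dihydroxy-6-methylbenzoyloxy)-2-hydroxy-3,6-dimethylbenzoate
Product: 11 benzyl 2-hydroxy-4-(2-hydroxy-4-methoxy-6-methylbenzoyloxy)-3,6-dimethylbenzoate
Conditions: MeI (1.1 equiv), K2CO3 (1.1 equiv), acetone, rt
Reagents that add atoms: iodomethane, CI
Why: Williamson O-methylation of the only unchelated phenol: the ring A 4-OH is para to the ester carbonyl and the most acidic, while the 2-OH and 2'-OH are hydrogen-bonded to their ester carbonyls and flanked on both sides. One equivalent of base and electrophile at room temperature should stop at the monoether.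

Step 7
Reactants: 11 benzyl 2-hydroxy-4-(2-hydroxy-4-methoxy-6-methylbenzoyloxy)-3,6-dimethylbenzoate
Product: 13 benzyl 4-(3-formyl-2-hydroxy-4-methoxy-6-methylbenzoyloxy)-2-hydroxy-3,6-dimethylbenzoate, via hydroxymethyl phenol 12 (not isolated)
Conditions: MgCl2 (3 equiv), Et3N (4 equiv), (CH2O)n (6 equiv), MeCN, 80 °C; 1 M HCl
Reagents that add atoms: paraformaldehyde (as formaldehyde), C=O
Why: Magnesium-mediated ortho-formylation (Casnati–Skattebøl type): the magnesium phenoxide of the ring A 2-OH binds formaldehyde and delivers it to the adjacent C3 to give 12, which a second formaldehyde oxidises to the aldehyde by hydride transfer. C3 is the only unsubstituted position ortho to a free phenol in the molecule and is further activated by the 4-OMe, so the site selectivity is structural.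

Step 8
Reactants: 13 benzyl 4-(3-formyl-2-hydroxy-4-methoxy-6-methylbenzoyloxy)-2-hydroxy-3,6-dimethylbenzoate
Product: 14 baeomycesic acid, 4-[(3-formyl-2-hydroxy-4-methoxy-6-methylbenzoyl)oxy]-2-hydroxy-3,6-dimethylbenzoic acid
Conditions: H2 (1 atm), 10% Pd/C, EtOAc, rt, stopped after uptake of one equivalent
Reagents that add atoms: none
Why: Hydrogenolysis of the benzylic C–O bond over palladium under neutral conditions releases the acid without touching the aryl ester. The chelated aromatic aldehyde is reduced much more slowly than the benzyl ester is cleaved.

## Compound list

1 | 2,2,6-trimethyl-4H-1,3-dioxin-4-one | CC1=CC(=O)OC(C)(C)O1 | starting material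
2 | 2,2-dimethyl-6-(2-oxopropyl)-4H-1,3-dioxin-4-one | CC(=O)CC1=CC(=O)OC(C)(C)O1 | intermediate
3 | 2,2-dimethyl-6-(2,4-dioxopentyl)-4H-1,3-dioxin-4-one | CC(=O)CC(=O)CC1=CC(=O)OC(C)(C)O1 | intermediate
4 | atraric acid (methyl 2,4-dihydroxy-3,6-dimethylbenzoate) | COC(=O)c1c(C)cc(O)c(C)c1O | starting material
5 | 2,4-dihydroxy-3,6-dimethylbenzoic acid | Cc1cc(O)c(C)c(O)c1C(=O)O | intermediate
6 | benzyl 2,4-dihydroxy-3,6-dimethylbenzoate | Cc1cc(O)c(C)c(O)c1C(=O)OCc1ccccc1 | intermediate
7 | oct-1-ene-1,3,5,7-tetrone (acylketene) | CC(=O)CC(=O)CC(=O)C=C=O | intermediate (not isolated)
8 | benzyl 2-hydroxy-3,6-dimethyl-4-[(3,5,7-trioxooctanoyl)oxy]benzoate | CC(=O)CC(=O)CC(=O)CC(=O)Oc1cc(C)c(C(=O)OCc2ccccc2)c(O)c1C | intermediate (not isolated)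
9 | benzyl 2-hydroxy-4-[(2-hydroxy-2-methyl-4,6-dioxocyclohexane-1-carbonyl)oxy]-3,6-dimethylbenzoate (two transient stereocentres, formed without control and lost on aromatisation) | CC1(O)CC(=O)CC(=O)C1C(=O)Oc1cc(C)c(C(=O)OCc2ccccc2)c(O)c1C | intermediate (not isolated)
10 | benzyl 4-(2,4-dihydroxy-6-methylbenzoyloxy)-2-hydroxy-3,6-dimethylbenzoate | Cc1cc(O)cc(O)c1C(=O)Oc1cc(C)c(C(=O)OCc2ccccc2)c(O)c1C | intermediate
11 | benzyl 2-hydroxy-4-(2-hydroxy-4-methoxy-6-methylbenzoyloxy)-3,6-dimethylbenzoate | COc1cc(C)c(C(=O)Oc2cc(C)c(C(=O)OCc3ccccc3)c(O)c2C)c(O)c1 | intermediate
12 | benzyl 2-hydroxy-4-[2-hydroxy-3-(hydroxymethyl)-4-methoxy-6-methylbenzoyloxy]-3,6-dimethylbenzoate | COc1cc(C)c(C(=O)Oc2cc(C)c(C(=O)OCc3ccccc3)c(O)c2C)c(O)c1CO | intermediate (not isolated)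
13 | benzyl 4-(3-formyl-2-hydroxy-4-methoxy-6-methylbenzoyloxy)-2-hydroxy-3,6-dimethylbenzoate | COc1cc(C)c(C(=O)Oc2cc(C)c(C(=O)OCc3ccccc3)c(O)c2C)c(O)c1C=O | intermediate
14 | baeomycesic acid, 4-[(3-formyl-2-hydroxy-4-methoxy-6-methylbenzoyl)oxy]-2-hydroxy-3,6-dimethylbenzoic acid | COc1cc(C)c(C(=O)Oc2cc(C)c(C(=O)O)c(O)c2C)c(O)c1C=O | target

## Step count and risks

Total step count: 8. Longest linear sequence: 6 steps (steps 1, 2, 5, 6, 7, 8; the ring B branch through steps 3, 4, 5, 6, 7, 8 is equally long).

**Step 5 (key step).** Two processes are most likely to spoil it. First, the acylketene may cyclise onto its own enol oxygen or dimerise before the phenol captures it, since a phenol is a weaker nucleophile than an aliphatic alcohol. Second, at the triketo ester stage, acyl substitution with loss of the ring B aryloxide (lactonisation or Claisen closure) may outrun the aldol, because an aryloxide para to an ester is a good leaving group. The fallback makes the depside bond by classical anhydride-activated esterification of a preformed ring A acid; it sets out from 6 and rejoins the route at 11, so step 6 is skipped as well. Purchased methyl 2,4-dihydroxy-6-methylbenzoate F1 would be methylated at its unchelated 4-OH (MeI, K2CO3, acetone) to methyl 2-hydroxy-4-methoxy-6-methylbenzoate F2. The hindered ester would be cleaved (KOH, aqueous DMSO, 90 °C, or cold conc. H2SO4) to 2-hydroxy-4-methoxy-6-methylbenzoic acid F3. F3 would be condensed with 6 using trifluoroacetic anhydride in toluene at rt; the mixed anhydride acylates the unchelated 4'-OH and gives 11.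

**Step 7.** The depside link may be cleaved at 80 °C by the magnesium methoxide that the redox stage generates, or by the basic medium. Alternatively the reaction may stall because the chelated, ester-bearing phenoxide is a poor nucleophile. The fallback changes both the order and the mechanism; it sets out from 10 and returns at 13. The resorcinol ring of 10 would be formylated under Lewis acid conditions (Rieche formylation: Cl2CHOMe, TiCl4, CH2Cl2, −20 → 0 °C, then aq. HCl). Titanium bound to the 2- and 4-oxygens directs the electrophile to C3 between them, and ring A is far more electron-rich than ring B. This gives benzyl 4-(3-formyl-2,4-dihydroxy-6-methylbenzoyloxy)-2-hydroxy-3,6-dimethylbenzoate F4. The more acidic and less hindered 4-OH of F4 would then be methylated (MeI, K2CO3, acetone, rt) to give 13.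

**Step 2.** Incomplete dianion formation, proton transfer or O-acylation may lower conversion, and the product may self-condense by aldol closure during the quench, since 3 is a masked 1,3,5,7-tetracarbonyl compound. The fallback brings both carbonyl carbons in as one ketal-masked unit; it sets out from 1 and returns at 3. Purchased ethyl (2-methyl-1,3-dioxolan-2-yl)acetate F5 would be converted into N-methoxy-N-methyl-2-(2-methyl-1,3-dioxolan-2-yl)acetamide F6 (MeNHOMe·HCl, iPrMgCl, THF, −20 °C). The lithium dienolate of 1 (LiHMDS, THF, −78 °C) would be acylated with F6 to give 2,2-dimethyl-6-[3-(2-methyl-1,3-dioxolan-2-yl)-2-oxopropyl]-4H-1,3-dioxin-4-one F7. The dioxolane of F7 would be hydrolysed (1 M HCl, THF, rt) to give 3.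

**Step 8.** Reduction of the formyl group to the hydroxymethyl or methyl stage may compete with debenzylation if the catalyst is too active or the reaction runs on. The fallback replaces the benzyl ester by an allyl ester, which is removed without hydrogen; it sets out from 5 and rejoins the route at the target 14.
- Acid 5 would be alkylated with allyl bromide (KHCO3, DMF, rt) to allyl 2,4-dihydroxy-3,6-dimethylbenzoate F8.
- F8 would be taken through the same three operations as 6: ketene capture and aromatisation with 3, 4-O-methylation, and magnesium-mediated formylation.
- These give in turn allyl 4-(2,4-dihydroxy-6-methylbenzoyloxy)-2-hydroxy-3,6-dimethylbenzoate F9, allyl 2-hydroxy-4-(2-hydroxy-4-methoxy-6-methylbenzoyloxy)-3,6-dimethylbenzoate F10 and allyl 4-(3-formyl-2-hydroxy-4-methoxy-6-methylbenzoyloxy)-2-hydroxy-3,6-dimethylbenzoate F11.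
- The allyl group of F11 would be transferred to sodium p-toluenesulfinate with catalytic Pd(PPh3)4 in THF/MeOH at rt, a neutral, non-reductive release of 14.

## Further compounds

F1 | step 5 | methyl 2,4-dihydroxy-6-methylbenzoate (purchased) | COC(=O)c1c(C)cc(O)cc1O
F2 | step 5 | methyl 2-hydroxy-4-methoxy-6-methylbenzoate | COC(=O)c1c(C)cc(OC)cc1O
F3 | step 5 | 2-hydroxy-4-methoxy-6-methylbenzoic acid | COc1cc(C)c(C(=O)O)c(O)c1
F4 | step 7 | benzyl 4-(3-formyl-2,4-dihydroxy-6-methylbenzoyloxy)-2-hydroxy-3,6-dimethylbenzoate | Cc1cc(O)c(C=O)c(O)c1C(=O)Oc1cc(C)c(C(=O)OCc2ccccc2)c(O)c1C
F5 | step 2 | ethyl (2-methyl-1,3-dioxolan-2-yl)acetate (purchased) | CCOC(=O)CC1(C)OCCO1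
F6 | step 2 | N-methoxy-N-methyl-2-(2-methyl-1,3-dioxolan-2-yl)acetamide | CON(C)C(=O)CC1(C)OCCO1
F7 | step 2 | 2,2-dimethyl-6-[3-(2-methyl-1,3-dioxolan-2-yl)-2-oxopropyl]-4H-1,3-dioxin-4-one | CC1(CC(=O)CC2=CC(=O)OC(C)(C)O2)OCCO1
F8 | step 8 | allyl 2,4-dihydroxy-3,6-dimethylbenzoate | Cc1cc(O)c(C)c(O)c1C(=O)OCC=C
F9 | step 8 | allyl 4-(2,4-dihydroxy-6-methylbenzoyloxy)-2-hydroxy-3,6-dimethylbenzoate | Cc1cc(O)cc(O)c1C(=O)Oc1cc(C)c(C(=O)OCC=C)c(O)c1C
F10 | step 8 | allyl 2-hydroxy-4-(2-hydroxy-4-methoxy-6-methylbenzoyloxy)-3,6-dimethylbenzoate | COc1cc(C)c(C(=O)Oc2cc(C)c(C(=O)OCC=C)c(O)c2C)c(O)c1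
F11 | step 8 | allyl 4-(3-formyl-2-hydroxy-4-methoxy-6-methylbenzoyloxy)-2-hydroxy-3,6-dimethylbenzoate | COc1cc(C)c(C(=O)Oc2cc(C)c(C(=O)OCC=C)c(O)c2C)c(O)c1C=O
A1 | alternative 1 | benzyl 2-(benzyloxy)-4-{[3-(tert-butyldimethylsilyloxymethyl)-2-hydroxy-4-methoxy-6-methylbenzoyl]oxy}-3,6-dimethylbenzoate | COc1cc(C)c(C(=O)Oc2cc(C)c(C(=O)OCc3ccccc3)c(OCc3ccccc3)c2C)c(O)c1CO[Si](C)(C)C(C)(C)C
A2 | alternative 1 | benzyl 2-(benzyloxy)-4-{[(2E)-5-diazo-3-methyl-4-oxopent-2-enoyl]oxy}-3,6-dimethylbenzoate | Cc1cc(OC(=O)/C=C(\C)C(=O)C=[N+]=[N-])c(C)c(OCc2ccccc2)c1C(=O)OCc1ccccc1
A3 | alternative 1 | tert-butyl[(3-methoxyprop-2-yn-1-yl)oxy]dimethylsilane | COC#CCO[Si](C)(C)C(C)(C)C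
A4 | alternative 2 | benzyl 2-(benzyloxy)-4-(2-hydroxy-4-methoxy-6-methylbenzoyloxy)-3,6-dimethylbenzoate | COc1cc(C)c(C(=O)Oc2cc(C)c(C(=O)OCc3ccccc3)c(OCc3ccccc3)c2C)c(O)c1
A5 | alternative 2 | benzyl 2-(benzyloxy)-4-(but-2-ynoyloxy)-3,6-dimethylbenzoate | CC#CC(=O)Oc1cc(C)c(C(=O)OCc2ccccc2)c(OCc2ccccc2)c1C
A6 | alternative 2 | [(1,3-dimethoxybuta-1,3-dien-1-yl)oxy]trimethylsilane (Brassard diene, C1=C2 isomer mixture as prepared) | COC(=C)C=C(OC)O[Si](C)(C)C
A7 | alternative 3 | benzyl 4-(3-formyl-2,4-dimethoxy-6-methylbenzoyloxy)-2-hydroxy-3,6-dimethylbenzoate | COc1cc(C)c(C(=O)Oc2cc(C)c(C(=O)OCc3ccccc3)c(O)c2C)c(OC)c1C=O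
A8 | alternative 3 | 3-iodo-2,6-dimethoxy-4-methylbenzaldehyde | COc1cc(C)c(I)c(OC)c1C=O
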